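**Retrosynthetic overview**
1. Target 30 ⇐ spiro-epoxide 29 (HCl opening at C13) ⇐ α-methylene lactone 28 (nucleophilic epoxidation).
2. γ-Lactone 28 ⇐ tiglate 26 ⇐ macrocyclic hydroxy ester 24; the 10-membered carbocycle is closed at C7–C8 by an intramolecular indium Barbier allylation of bromo-aldehyde 22.
3. 22 ⇐ cross-metathesis on the C6 vinyl carbinol (chelation-controlled vinyl addition) and reduction of the C8 ester.
4. Furanone with the C10 quaternary centre, C9 and C8 ⇐ key step: asymmetric epoxidation and 1,2-acyl-shift ring contraction of 4-pyranone-3-carboxylate 11 (⇐ ynoic acid 7 + methyl acetoacetate).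
5. C4/C5 ⇐ Marshall anti-propargylation of 2,2-dimethoxyacetaldehyde. Ring order: pyranone → furanone (contraction) → carbocycle → γ-lactone → epoxide.

Assumption: CO2, vinylmagnesium bromide, peroxides, HCl and protecting-group reagents are treated as reagents, not numbered starting materials; macrocycles are named with the germacrane numbering of the target (C1 ketone, C2=C3, 3,10-oxygen bridge), and "as in 30" means the same spatial arrangement as in the target.

**Route**

Step 1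
Reactants: 1 (R)-but-3-yn-2-ol
Product: 2 (R)-but-3-yn-2-yl methanesulfonate
Conditions: MsCl, Et3N, CH2Cl2, −78 to 0 °C
Reagents that add atoms: methanesulfonyl chloride CS(=O)(=O)Cl
Why: O-sulfonylation does not touch the C–O stereocentre, so the configuration is retained.

Step 2
Reactants: 2 (R)-but-3-yn-2-yl methanesulfonate; 3 2,2-dimethoxyacetaldehyde (freshly distilled)
Product: 5 (2S,3S)-1,1-dimethoxy-3-methylpent-4-yn-2-ol, via allenylzinc 4 (not isolated)
Conditions: Pd(OAc)2 (5 mol%), PPh3 (5 mol%), Et2Zn (3 equiv), THF, −78 to −20 °C; aq NH4Cl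
Reagents that add atoms: none
Why: Marshall propargylation; anti-SN2′ palladation gives a configurationally defined allenylzinc that adds through a cyclic SE2′ transition state, so C4 comes from the mesylate and the anti C5 carbinol is set under reagent control.

Step 3
Reactants: 5 (2S,3S)-1,1-dimethoxy-3-methylpent-4-yn-2-ol
Product: 6 1-({[(2S,3S)-1,1-dimethoxy-3-methylpent-4-yn-2-yl]oxy}methyl)-4-methoxybenzene
Conditions: NaH, PMBCl, n-Bu4NI (cat.), THF/DMF, 0 °C to rt
Reagents that add atoms: 4-methoxybenzyl chloride COc1ccc(CCl)cc1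
Why: Williamson etherification of the alkoxide; the PMB ether is chosen because it can chelate in step 9.

Step 4
Reactants: 6 PMB ether
Product: 7 (4S,5S)-6,6-dimethoxy-5-[(4-methoxybenzyl)oxy]-4-methylhex-2-ynoic acid
Conditions: n-BuLi, THF, −78 °C; CO2; cold 1 M HCl to pH 3
Reagents that add atoms: carbon dioxide O=C=O
Why: Carboxylation of the lithium acetylide; the propargylic stereocentre is not acidic under these conditions.

Step 5
Reactants: 7 ynoic acid; 8 methyl acetoacetate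
Product: 11 methyl 6-{(2R,3S)-4,4-dimethoxy-3-[(4-methoxybenzyl)oxy]butan-2-yl}-2-methyl-4-oxo-4H-pyran-3-carboxylate, via acid chloride 9 (not isolated), via triketo ester 10 (not isolated)
Conditions: 1-chloro-N,N,2-trimethylprop-1-en-1-amine, CH2Cl2, 0 °C; then 8, MgCl2, pyridine, 0 °C to rt; then Et3N, rt
Reagents that add atoms: none
Why: Magnesium-enolate C-acylation of the β-keto ester by the ynoyl chloride, then 6-endo oxa-Michael closure of the acetyl enol onto the ynone gives the 4-pyranone; no stereocentre is involved.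

Step 6
Reactants: 11 pyranone ester
Product: 13 methyl 2-[(2R)-5-{(2R,3S)-4,4-dimethoxy-3-[(4-methoxybenzyl)oxy]butan-2-yl}-2-methyl-3-oxo-2,3-dihydrofuran-2-yl]-2-oxoacetate, via pyranone epoxide 12 (not isolated)
Conditions: Sc(OTf)3 (10 mol%), chiral N,N′-dioxide L-PiPr2 (11 mol%), 30% aq H2O2 (1.1 equiv), THF, 0 °C; then 4 Å MS, 35 °C
Reagents that add atoms: hydrogen peroxide OO
Why: Proposed new method: the chiral Sc(III) complex binds the β-keto ester in bidentate fashion, so hydroperoxide adds only at the doubly activated C2 and closes to the 2,3-epoxide on one face. Lewis-acid ionisation of the C2–O bond (cation stabilised by the ring oxygen) then triggers an invertive 1,2-shift of the ring acyl carbon from C3 to C2. This contracts the pyranone to the 3(2H)-furanone, sets the C10 quaternary centre and leaves C3 as the exocyclic α-keto ester; C3 carries no hydrogen, so aromatisation to a 3-hydroxypyranone is impossible. The ligand enantiomer is chosen to give (2R)-13. Closest known reactions: N,N′-dioxide–Sc(III)-catalysed epoxidation of 2-alkylidene-1,3-dicarbonyls with H2O2, and the Lewis-acid acyl-shift ring contraction of cyclic α,β-epoxy ketones (semipinacol type).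

Step 7
Reactants: 13 keto ester
Product: 14 methyl (2R)-2-hydroxy-2-[(2S)-5-{(2R,3S)-4,4-dimethoxy-3-[(4-methoxybenzyl)oxy]butan-2-yl}-2-methyl-3-oxo-2,3-dihydrofuran-2-yl]acetate
Conditions: Zn(BH4)2, Et2O, −78 °C; aq NH4Cl
Reagents that add atoms: none
Why: Chelation-controlled reduction of the highly electrophilic α-keto ester carbonyl; Zn(II) bridges the C9 ketone and the furanone oxygen functions and hydride enters the open face of the chelate, giving the C9 configuration of the target; the vinylogous ester is inert at −78 °C.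

Step 8
Reactants: 14 hydroxy ester
Product: 17 methyl (2R)-2-[(2S)-5-{(2R,3S)-3-[(4-methoxybenzyl)oxy]-4-oxobutan-2-yl}-2-methyl-3-oxo-2,3-dihydrofuran-2-yl]-2-[(triethylsilyl)oxy]acetate, via silyl ether acetal 15 (not isolated), via collidinium salt 16 (not isolated)
Conditions: TESOTf (3.5 equiv), 2,4,6-collidine, CH2Cl2, 0 °C; then H2O, rt
Reagents that add atoms: triethylsilyl trifluoromethanesulfonate CC[Si](CC)(CC)OS(=O)(=O)C(F)(F)F; water O
Why: Silylation of the C9 hydroxyl, then chemoselective silyl-triflate/collidine cleavage of the dimethyl acetal through a pyridinium salt hydrolysed under non-acidic conditions; the PMB ether, ester and α-stereocentre are not affected.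

Step 9
Reactants: 17 aldehyde
Product: 19 methyl (2R)-2-[(2S)-5-{(2R,3S,4S)-3-[(4-methoxybenzyl)oxy]-4-[(triethylsilyl)oxy]hex-5-en-2-yl}-2-methyl-3-oxo-2,3-dihydrofuran-2-yl]-2-[(triethylsilyl)oxy]acetate, via magnesium alkoxide 18 (not isolated)
Conditions: MgBr2·OEt2, CH2Cl2, −78 °C; vinylMgBr (1.3 equiv); then TESOTf, 2,6-lutidine, −78 to −40 °C
Reagents that add atoms: vinylmagnesium bromide C=C[Mg]Br; triethylsilyl trifluoromethanesulfonate CC[Si](CC)(CC)OS(=O)(=O)C(F)(F)F
Why: Cram-chelate Grignard addition; Mg(II) bridges the aldehyde and PMB-ether oxygens and vinyl adds from the hydrogen side, giving the 5,6-syn (6S) carbinol, which is silylated in the same flask.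

Step 10
Reactants: 19 bis-silyl ether ester
Product: 20 (2R)-2-[(2S)-5-{(2R,3S,4S)-3-[(4-methoxybenzyl)oxy]-4-[(triethylsilyl)oxy]hex-5-en-2-yl}-2-methyl-3-oxo-2,3-dihydrofuran-2-yl]-2-[(triethylsilyl)oxy]acetaldehyde
Conditions: DIBAL-H (1.1 equiv), CH2Cl2, −78 °C; MeOH, aq Rochelle salt
Reagents that add atoms: none
Why: DIBAL half-reduction of the α-silyloxy methyl ester through the aluminium hemiacetal, which is stable at −78 °C; the vinylogous ester is much less electrophilic.

Step 11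
Reactants: 20 aldehyde; 21 methyl 2-(bromomethyl)acrylate
Product: 22 methyl (2Z,4S,5S,6R)-2-(bromomethyl)-5-[(4-methoxybenzyl)oxy]-6-{(5S)-5-methyl-4-oxo-5-[(1R)-2-oxo-1-[(triethylsilyl)oxy]ethyl]-4,5-dihydrofuran-2-yl}-4-[(triethylsilyl)oxy]hept-2-enoate
Conditions: Hoveyda–Grubbs II (10 mol%), 21 (8 equiv), CH2Cl2, 40 °C
Reagents that add atoms: none
Why: Olefin cross-metathesis of the terminal alkene with the 1,1-disubstituted acrylate (ethene lost); thermodynamic control places the ester trans to the chain, giving the (Z)-bromide.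

Step 12
Reactants: 22 bromo-aldehyde
Product: 24 methyl 8-hydroxy-5-[(4-methoxybenzyl)oxy]-1-oxo-6,9-bis[(triethylsilyl)oxy]-3,10-epoxygermacra-2,11(13)-dien-12-oate (all centres as in 30), via allylindium 23 (not isolated)
Conditions: In powder (3 equiv), THF/H2O (4:1), slow addition to 0.002 M, rt
Reagents that add atoms: none
Why: Intramolecular Barbier allylation closes the 10-membered ring at C7–C8; the (Z)-allylindium reacts through a chair transition state (syn adduct), Felkin–Anh attack on the α-silyloxy aldehyde sets C8, and attack anti to the allylic C6 oxygen (inside-alkoxy) sets C7, all three preferences converging on the target configuration.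

Step 13
Reactants: 24 macrocyclic hydroxy ester; 25 tigloyl chloride [(2E)-2-methylbut-2-enoyl chloride]
Product: 26 methyl 5-[(4-methoxybenzyl)oxy]-8-{[(2E)-2-methylbut-2-enoyl]oxy}-1-oxo-6,9-bis[(triethylsilyl)oxy]-3,10-epoxygermacra-2,11(13)-dien-12-oate (all centres as in 30)
Conditions: 25, Et3N, DMAP, CH2Cl2, 0 °C to rt
Reagents that add atoms: none
Why: DMAP-catalysed acylation of the only free hydroxyl; it installs the tiglate and blocks O8 so that the lactone can later close only on O6.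

Step 14
Reactants: 26 tiglate
Product: 28 5,9-dihydroxy-8-{[(2E)-2-methylbut-2-enoyl]oxy}-1-oxo-3,10-epoxygermacra-2,11(13)-dien-12,6-olide (all centres as in 30), via trihydroxy ester 27 (not isolated)
Conditions: HCl (0.3 equiv), HFIP/CH2Cl2 (1:1), 1,3-dimethoxybenzene, 0 °C to rt; aq NaHCO3
Reagents that add atoms: none
Why: Acidolysis removes the PMB ether (cation trapped by the arene) and both TES ethers, and the freed γ-hydroxy ester lactonises to the trans-fused γ-lactone, favoured over the δ-lactones possible through O5 or O9.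

Step 15
Reactants: 28 α-methylene lactone
Product: 29 11,13-epoxide of 28 (spiro-epoxide oxygen on the face of H-7)
Conditions: t-BuOOH (2 equiv), DBU (0.3 equiv), CH2Cl2, −20 °C
Reagents that add atoms: tert-butyl hydroperoxide CC(C)(C)OO
Why: Weitz–Scheffer nucleophilic epoxidation, selective for the exo-methylene lactone over the tiglate and the furanone; oxygen is delivered anti to the C8 substituent, and the low temperature and sub-stoichiometric base suppress retro-aldol at C9–C10.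

Step 16
Reactants: 29 spiro-epoxide
Product: 30 (4R,5S,6S,7S,8S,9S,10S,11S)-13-chloro-5,9,11-trihydroxy-8-{[(2E)-2-methylbut-2-enoyl]oxy}-1-oxo-3,10-epoxygermacr-2-en-12,6-olide (CNP0340393.1)
Conditions: HCl (1 M in Et2O, 3 equiv), LiCl, THF, 0 °C
Reagents that add atoms: hydrogen chloride Cl
Why: Acid-assisted SN2 opening of the epoxide by chloride at the primary carbon; C11 is not touched and keeps its hydroxyl configuration.

**Compound list**

1 | (R)-but-3-yn-2-ol | C#C[C@@H](C)O | starting material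
2 | (R)-but-3-yn-2-yl methanesulfonate | C#C[C@@H](C)OS(C)(=O)=O | intermediate
3 | 2,2-dimethoxyacetaldehyde | COC(OC)C=O | starting material
4 | (aS)-buta-1,2-dien-1-yl(ethyl)zinc | CC[Zn]C=[C@@]=CC | intermediate (not isolated)
5 | (2S,3S)-1,1-dimethoxy-3-methylpent-4-yn-2-ol | COC(OC)[C@@H](O)[C@@H](C)C#C | intermediate
6 | 1-({[(2S,3S)-1,1-dimethoxy-3-methylpent-4-yn-2-yl]oxy}methyl)-4-methoxybenzene | COC(OC)[C@@H](OCc1ccc(OC)cc1)[C@@H](C)C#C | intermediate
7 | (4S,5S)-6,6-dimethoxy-5-[(4-methoxybenzyl)oxy]-4-methylhex-2-ynoic acid | COC(OC)[C@@H](OCc1ccc(OC)cc1)[C@@H](C)C#CC(=O)O | intermediate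
8 | methyl acetoacetate | CC(=O)CC(=O)OC | starting material
9 | (4S,5S)-6,6-dimethoxy-5-[(4-methoxybenzyl)oxy]-4-methylhex-2-ynoyl chloride | COC(OC)[C@@H](OCc1ccc(OC)cc1)[C@@H](C)C#CC(=O)Cl | intermediate (not isolated)
10 | methyl (6S,7S)-2-acetyl-8,8-dimethoxy-7-[(4-methoxybenzyl)oxy]-6-methyl-3-oxooct-4-ynoate (enolised) | COC(OC)[C@@H](OCc1ccc(OC)cc1)[C@@H](C)C#CC(=O)C(C(C)=O)C(=O)OC | intermediate (not isolated)
11 | methyl 6-{(2R,3S)-4,4-dimethoxy-3-[(4-methoxybenzyl)oxy]butan-2-yl}-2-methyl-4-oxo-4H-pyran-3-carboxylate | COC(OC)[C@@H](OCc1ccc(OC)cc1)[C@@H](C)C1=CC(=O)C(C(=O)OC)=C(C)O1 | intermediate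
12 | methyl (1S,6S)-3-{(2R,3S)-4,4-dimethoxy-3-[(4-methoxybenzyl)oxy]butan-2-yl}-1-methyl-5-oxo-2,7-dioxabicyclo[4.1.0]hept-3-ene-6-carboxylate | COC(OC)[C@@H](OCc1ccc(OC)cc1)[C@@H](C)C1=CC(=O)[C@]2(C(=O)OC)O[C@]2(C)O1 | intermediate (not isolated)
13 | methyl 2-[(2R)-5-{(2R,3S)-4,4-dimethoxy-3-[(4-methoxybenzyl)oxy]butan-2-yl}-2-methyl-3-oxo-2,3-dihydrofuran-2-yl]-2-oxoacetate | COC(OC)[C@@H](OCc1ccc(OC)cc1)[C@@H](C)C1=CC(=O)[C@@](C)(O1)C(=O)C(=O)OC | intermediate
14 | methyl (2R)-2-hydroxy-2-[(2S)-5-{(2R,3S)-4,4-dimethoxy-3-[(4-methoxybenzyl)oxy]butan-2-yl}-2-methyl-3-oxo-2,3-dihydrofuran-2-yl]acetate | COC(OC)[C@@H](OCc1ccc(OC)cc1)[C@@H](C)C1=CC(=O)[C@@](C)(O1)[C@@H](O)C(=O)OC | intermediate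
15 | triethylsilyl ether of 14 (dimethyl acetal intact) | COC(OC)[C@@H](OCc1ccc(OC)cc1)[C@@H](C)C1=CC(=O)[C@@](C)(O1)[C@@H](O[Si](CC)(CC)CC)C(=O)OC | intermediate (not isolated)
16 | N-(α-methoxyalkyl)-2,4,6-trimethylpyridinium triflate formed from 15 at the acetal carbon (both epimers at that carbon) | COC([n+]1c(C)cc(C)cc1C)[C@@H](OCc1ccc(OC)cc1)[C@@H](C)C1=CC(=O)[C@@](C)(O1)[C@@H](O[Si](CC)(CC)CC)C(=O)OC.[O-]S(=O)(=O)C(F)(F)F | intermediate (not isolated)
17 | methyl (2R)-2-[(2S)-5-{(2R,3S)-3-[(4-methoxybenzyl)oxy]-4-oxobutan-2-yl}-2-methyl-3-oxo-2,3-dihydrofuran-2-yl]-2-[(triethylsilyl)oxy]acetate | O=C[C@@H](OCc1ccc(OC)cc1)[C@@H](C)C1=CC(=O)[C@@](C)(O1)[C@@H](O[Si](CC)(CC)CC)C(=O)OC | intermediate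
18 | bromomagnesium alkoxide of the (4S)-allylic alcohol from 17 | C=C[C@H](O[Mg]Br)[C@@H](OCc1ccc(OC)cc1)[C@@H](C)C1=CC(=O)[C@@](C)(O1)[C@@H](O[Si](CC)(CC)CC)C(=O)OC | intermediate (not isolated)
19 | methyl (2R)-2-[(2S)-5-{(2R,3S,4S)-3-[(4-methoxybenzyl)oxy]-4-[(triethylsilyl)oxy]hex-5-en-2-yl}-2-methyl-3-oxo-2,3-dihydrofuran-2-yl]-2-[(triethylsilyl)oxy]acetate | C=C[C@H](O[Si](CC)(CC)CC)[C@@H](OCc1ccc(OC)cc1)[C@@H](C)C1=CC(=O)[C@@](C)(O1)[C@@H](O[Si](CC)(CC)CC)C(=O)OC | intermediate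
20 | (2R)-2-[(2S)-5-{(2R,3S,4S)-3-[(4-methoxybenzyl)oxy]-4-[(triethylsilyl)oxy]hex-5-en-2-yl}-2-methyl-3-oxo-2,3-dihydrofuran-2-yl]-2-[(triethylsilyl)oxy]acetaldehyde | C=C[C@H](O[Si](CC)(CC)CC)[C@@H](OCc1ccc(OC)cc1)[C@@H](C)C1=CC(=O)[C@@](C)(O1)[C@@H](O[Si](CC)(CC)CC)C=O | intermediate
21 | methyl 2-(bromomethyl)acrylate | C=C(CBr)C(=O)OC | starting material
22 | methyl (2Z,4S,5S,6R)-2-(bromomethyl)-5-[(4-methoxybenzyl)oxy]-6-{(5S)-5-methyl-4-oxo-5-[(1R)-2-oxo-1-[(triethylsilyl)oxy]ethyl]-4,5-dihydrofuran-2-yl}-4-[(triethylsilyl)oxy]hept-2-enoate | COC(=O)/C(CBr)=C/[C@H](O[Si](CC)(CC)CC)[C@@H](OCc1ccc(OC)cc1)[C@@H](C)C1=CC(=O)[C@@](C)(O1)[C@@H](O[Si](CC)(CC)CC)C=O | intermediate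
23 | allylindium reagent from 22 (In in place of Br) | COC(=O)/C(C[In])=C/[C@H](O[Si](CC)(CC)CC)[C@@H](OCc1ccc(OC)cc1)[C@@H](C)C1=CC(=O)[C@@](C)(O1)[C@@H](O[Si](CC)(CC)CC)C=O | intermediate (not isolated)
24 | methyl 8-hydroxy-5-[(4-methoxybenzyl)oxy]-1-oxo-6,9-bis[(triethylsilyl)oxy]-3,10-epoxygermacra-2,11(13)-dien-12-oate (all centres as in 30) | O[C@H]1[C@@H](C(=C)C(=O)OC)[C@H](O[Si](CC)(CC)CC)[C@@H](OCc3ccc(OC)cc3)[C@@H](C)C2=CC(=O)[C@@](C)(O2)[C@H]1O[Si](CC)(CC)CC | intermediate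
25 | tigloyl chloride, (2E)-2-methylbut-2-enoyl chloride | C/C=C(\C)C(Cl)=O | starting material
26 | 8-O-tiglate of 24 | C/C=C(\C)C(=O)O[C@H]1[C@@H](C(=C)C(=O)OC)[C@H](O[Si](CC)(CC)CC)[C@@H](OCc3ccc(OC)cc3)[C@@H](C)C2=CC(=O)[C@@](C)(O2)[C@H]1O[Si](CC)(CC)CC | intermediate
27 | methyl 5,6,9-trihydroxy-8-{[(2E)-2-methylbut-2-enoyl]oxy}-1-oxo-3,10-epoxygermacra-2,11(13)-dien-12-oate (all centres as in 30) | C/C=C(\C)C(=O)O[C@H]1[C@@H](C(=C)C(=O)OC)[C@H](O)[C@@H](O)[C@@H](C)C2=CC(=O)[C@@](C)(O2)[C@H]1O | intermediate (not isolated)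
28 | 5,9-dihydroxy-8-{[(2E)-2-methylbut-2-enoyl]oxy}-1-oxo-3,10-epoxygermacra-2,11(13)-dien-12,6-olide (all centres as in 30) | C/C=C(\C)C(=O)O[C@H]1[C@@H]2[C@H](OC(=O)C2=C)[C@@H](O)[C@@H](C)C2=CC(=O)[C@@](C)(O2)[C@H]1O | intermediate
29 | 11,13-epoxide of 28 (epoxide oxygen on the face of H-7) | C/C=C(\C)C(=O)O[C@H]1[C@@H]2[C@H](OC(=O)[C@]23CO3)[C@@H](O)[C@@H](C)C2=CC(=O)[C@@](C)(O2)[C@H]1O | intermediate
30 | (4R,5S,6S,7S,8S,9S,10S,11S)-13-chloro-5,9,11-trihydroxy-8-{[(2E)-2-methylbut-2-enoyl]oxy}-1-oxo-3,10-epoxygermacr-2-en-12,6-olide | C/C=C(\C)C(=O)O[C@H]1[C@@H]2[C@H](OC(=O)[C@]2(O)CCl)[C@@H](O)[C@@H](C)C2=CC(=O)[C@@](C)(O2)[C@H]1O | target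

**Step count and risks**

Total step count: 16. Longest linear sequence: 16 steps (from 1; 3, 8, 21 and 25 enter along the way).

Three steps most likely to fail:

Step 6 (the proposed epoxidation and ring contraction). The risks are peroxide attack at the wrong pyranone position, ester rather than acyl migration, and loss of enantiopurity in the shift. The fallback uses known chemistry only; it sets out from 6 and comes back at 14. Lithiated 6 is added to the lithium alkoxide of (S)-N,N-dimethyllactamide to give (2S,6S,7S)-2-hydroxy-8,8-dimethoxy-7-[(4-methoxybenzyl)oxy]-6-methyloct-4-yn-3-one F1. Diethylamine in ethanol cyclises this hydroxy ynone to 5-{(2R,3S)-4,4-dimethoxy-3-[(4-methoxybenzyl)oxy]butan-2-yl}-2-methylfuran-3(2H)-one F2. TIPSOTf/Et3N converts it into the 3-silyloxyfuran F3. A Cu(II)–bis(oxazoline)-catalysed Mukaiyama aldol of F3 with methyl glyoxylate then forms the C9–C10 bond with both centres and gives 14.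

Step 11 (cross-metathesis of a hindered allylic silyl ether with a 1,1-disubstituted acrylate).

Step 12 (macrocyclising Barbier reaction). The risks are oligomerisation, wrong facial selectivity in the ring-forming transition state, and early lactonisation of the new O8 alkoxide onto the ester. The fallback changes from an in situ allylmetal to a preformed allylsilane cyclised by Lewis acid through an open transition state; it sets out from 20 and comes back at 24. Cross-metathesis of 20 with methyl 2-[(trimethylsilyl)methyl]acrylate gives the allylsilane aldehyde F4. BF3·OEt2 in CH2Cl2 at −78 °C and high dilution effects the intramolecular Hosomi–Sakurai allylation to 24.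

Further compounds
F1 | step 6 | (2S,6S,7S)-2-hydroxy-8,8-dimethoxy-7-[(4-methoxybenzyl)oxy]-6-methyloct-4-yn-3-one | COC(OC)[C@@H](OCc1ccc(OC)cc1)[C@@H](C)C#CC(=O)[C@H](C)O
F2 | step 6 | 5-{(2R,3S)-4,4-dimethoxy-3-[(4-methoxybenzyl)oxy]butan-2-yl}-2-methylfuran-3(2H)-one (both C2 epimers) | COC(OC)[C@@H](OCc1ccc(OC)cc1)[C@@H](C)C1=CC(=O)C(C)O1
F3 | step 6 | ({5-{(2R,3S)-4,4-dimethoxy-3-[(4-methoxybenzyl)oxy]butan-2-yl}-2-methylfuran-3-yl}oxy)triisopropylsilane | COC(OC)[C@@H](OCc1ccc(OC)cc1)[C@@H](C)c1cc(O[Si](C(C)C)(C(C)C)C(C)C)c(C)o1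
F4 | step 12 | allylsilane analogue of 22 (CH2SiMe3 in place of CH2Br) | COC(=O)/C(C[Si](C)(C)C)=C/[C@H](O[Si](CC)(CC)CC)[C@@H](OCc1ccc(OC)cc1)[C@@H](C)C1=CC(=O)[C@@](C)(O1)[C@@H](O[Si](CC)(CC)CC)C=O
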